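**Assumptions (one line each).** (R)-Linalool is commercial at ≥95% ee, and that ee is carried through unchanged. (E)-4-Acetoxy-2-methylbut-2-enal, the vitamin A C5 building block, is commercial. B-Allyldiisopinocampheylborane made from (−)-α-pinene is assumed to attack the Re face of the enal, which should give the (R)-carbinol; the sense is to be confirmed by Mosher analysis. Only skeleton-contributing starting materials and coupling reagents are numbered; simple reagents are listed with SMILES in each step.

## Retrosynthetic overview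
1. The C11–C12 bond (Ce–Cf) is made by a Biellmann allylic-sulfone alkylation with an allylic bromide, then Pd/superhydride desulfonylation. The partners are chroman allyl bromide **11** and the carbinol-bearing allyl sulfone **21**.
2. The carbinol (R) centre comes from Brown asymmetric allylation of a commercial (E)-α-methyl enal. The prenyl terminus is installed by cross-metathesis with 2-methyl-2-butene, so the E trisubstituted alkene needs no olefination.
3. The C2 quaternary centre is taken from (R)-linalool. The chroman is built by Suzuki coupling of linalool's vinyl group to a fluoronitroarene, then intramolecular SNAr of the tertiary alkoxide. The C–O bond at the stereocentre is never broken.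
4. The 6-OH comes from the nitro group (NO2 → NH2 → Bpin → OH). The E-allylic CH2 is introduced by SeO2 oxidation of linalool's prenyl terminus. Ring order: the aryl–C4 bond is formed first, then the pyran ring. There are no other rings.

## Route

**Step 1**
Reactants: 1 (2-fluoro-5-nitrotoluene)
Product: 2 (1-bromo-2-fluoro-3-methyl-5-nitrobenzene)
Conditions: NBS, conc. H2SO4, 60 °C
Reagents that add atoms: NBS, O=C1CCC(=O)N1Br
Why: Electrophilic aromatic bromination goes to the only position ortho to F and meta to NO2; no stereocentre is involved.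

**Step 2**
Reactants: 3 ((3R)-linalool) and 2
Product: 4 ((3R)-1-(2-fluoro-3-methyl-5-nitrophenyl)-3,7-dimethyloct-6-en-3-ol)
Conditions: (i) 9-BBN (1.0 equiv), THF, 0 °C → rt; (ii) 2, PdCl2(dppf), 3 M aq. K3PO4, THF, 50 °C
Reagents that add atoms: none (B and Pd are not retained)
Why: 9-BBN hydroborates the unhindered vinyl group in preference to the trisubstituted alkene, and the B-alkyl Suzuki–Miyaura coupling joins it to C–Br. The carbinol stereocentre is untouched, so it defines C2.

**Step 3**
Reactants: 4
Product: 5 ((2R)-2,8-dimethyl-2-(4-methylpent-3-en-1-yl)-6-nitrochromane)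
Conditions: KHMDS (1.2 equiv), THF/DMPU, −20 °C → rt
Reagents that add atoms: none (F leaves as KF)
Why: The tertiary alkoxide attacks the fluoride para to NO2 (SNAr, 6-exo ring closure), and the C2–O bond is not broken, so configuration is retained. Proposed new method: mechanism is addition–elimination through a Meisenheimer complex strongly stabilised by the para-nitro group. The closest known reactions are intramolecular SNAr alkoxide cyclisations onto p-fluoronitroarenes and Pd-catalysed closures of tertiary alcohols to 2,2-disubstituted chromans. The new feature is a hindered tertiary alkoxide attacking a di-ortho-substituted fluoride.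

**Step 4**
Reactants: 5
Product: 6 ((2R)-6-amino-2,8-dimethyl-2-(4-methylpent-3-en-1-yl)chromane)
Conditions: Fe powder, NH4Cl, EtOH/H2O 4:1, 70 °C
Reagents that add atoms: none
Why: Béchamp-type nitro reduction leaves the trisubstituted alkene intact, unlike H2/Pd.

**Step 5**
Reactants: 6
Product: 7 ((2R)-2,8-dimethyl-2-(4-methylpent-3-en-1-yl)-6-(Bpin)chromane)
Conditions: tBuONO, B2pin2, cat. benzoyl peroxide, MeCN, rt
Reagents that add atoms: B2pin2, CC1(C)OB(OC1(C)C)B1OC(C)(C)C(C)(C)O1
Why: Sandmeyer-type borylation goes through the diazonium and aryl radical under neutral conditions, so the acid-sensitive alkene is safe.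

**Step 6**
Reactants: 7
Product: 8 ((2R)-2,8-dimethyl-2-(4-methylpent-3-en-1-yl)chroman-6-ol)
Conditions: NaBO3·4H2O, THF/H2O 1:1, rt
Reagents that add atoms: sodium perborate, acting as the HOO⁻ source (OO); it supplies the phenol O
Why: Oxidative C–B to C–O conversion occurs without epoxidising the alkene, and C2 is untouched.

**Step 7**
Reactants: 8
Product: 9 (aryl TBS ether of 8)
Conditions: TBSCl, imidazole, DMF, rt
Reagents that add atoms: TBSCl, C[Si](C)(Cl)C(C)(C)C
Why: The phenol is protected so it survives SeO2 and the strong base and hydride steps later.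

**Step 8**
Reactants: 9
Product: 10 ((2R)-2-[(3E)-5-hydroxy-4-methylpent-3-en-1-yl]-6-(TBSO)-2,8-dimethylchromane)
Conditions: SeO2 (10 mol%), TBHP, CH2Cl2, 0 °C → rt
Reagents that add atoms: TBHP, CC(C)(C)OO, which supplies the allylic O
Why: Riley/Sharpless allylic oxidation (ene reaction then [2,3]-shift) functionalises the methyl trans to the chain, giving the E-allylic alcohol. The Z-alcohol and aldehyde by-products are removed by chromatography, and the C2 centre is remote.

**Step 9**
Reactants: 10
Product: 11 ((2R)-2-[(3E)-5-bromo-4-methylpent-3-en-1-yl]-6-(TBSO)-2,8-dimethylchromane)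
Conditions: CBr4, PPh3, CH2Cl2, 0 °C
Reagents that add atoms: CBr4, BrC(Br)(Br)Br
Why: Appel-type SN2 bromination of a primary allylic alcohol keeps the alkene geometry; the product is used crude.

**Step 10**
Reactants: 12 ((E)-4-acetoxy-2-methylbut-2-enal) and 13 ((+)-B-allyldiisopinocampheylborane, from (−)-α-pinene)
Product: 14 ((2E,4R)-3-methylhepta-2,6-diene-1,4-diol)
Conditions: 13 (1.2 equiv), Et2O, −78 °C; then 3 M NaOH, 30% H2O2, 0 °C → rt (also saponifies the acetate)
Reagents that add atoms: 13, which supplies the allyl group, C=CCB(C1CC2CC(C1C)C2(C)C)C1CC2CC(C1C)C2(C)C (isopinocampheyl stereochemistry from (−)-α-pinene)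
Why: Brown asymmetric allylation through a closed Zimmerman–Traxler transition state sets the carbinol centre (R) by reagent control (Re-face attack). Any minor (S)-carbinol epimer is a diastereomer of the final product and can be removed by chromatography or HPLC.

**Step 11**
Reactants: 14
Product: 15 ((2E,4R)-1,4-bis(TBSO)-3-methylhepta-2,6-diene)
Conditions: TBSCl (2.5 equiv), imidazole, DMF, rt
Reagents that add atoms: TBSCl, C[Si](C)(Cl)C(C)(C)C
Why: Both hydroxyls are protected; the carbinol centre is not involved.

**Step 12**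
Reactants: 15 and 16 (2-methyl-2-butene)
Product: 17 ((2E,4R)-1,4-bis(TBSO)-3,7-dimethylocta-2,6-diene)
Conditions: Hoveyda–Grubbs II (5 mol%), 16 (20 equiv), CH2Cl2, 40 °C
Reagents that add atoms: 16, CC=C(C)C, which supplies the =CMe2 terminus
Why: Cross-metathesis converts the fast-reacting terminal alkene to the prenyl group, while the hindered trisubstituted alkene flanked by OTBS groups stays inert; propene is lost and no stereocentre is changed.

**Step 13**
Reactants: 17
Product: 18 ((2E,4R)-4-(TBSO)-3,7-dimethylocta-2,6-dien-1-ol)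
Conditions: PPTS (0.2 equiv), MeOH, rt
Reagents that add atoms: none
Why: Mild acid selectively cleaves the unhindered primary allylic TBS ether over the secondary one.

**Step 14**
Reactants: 18
Product: 19 ((2E,4R)-1-bromo-4-(TBSO)-3,7-dimethylocta-2,6-diene)
Conditions: CBr4, PPh3, CH2Cl2, 0 °C
Reagents that add atoms: CBr4, BrC(Br)(Br)Br
Why: Appel bromination as in step 9; the product is used crude.

**Step 15**
Reactants: 19 and 20 (sodium benzenesulfinate)
Product: 21 (phenyl (2E,4R)-4-(TBSO)-3,7-dimethylocta-2,6-dien-1-yl sulfone)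
Conditions: 20 (1.5 equiv), DMF, 0 °C → rt
Reagents that add atoms: 20, [Na+].[O-]S(=O)c1ccccc1
Why: Sulfinate S-alkylation by SN2 at the primary allylic bromide gives the geranyl-type sulfone.

**Step 16**
Reactants: 21 (1.3 equiv) and 11
Product: 22 (allylic sulfone, mixture of epimers at the sulfone carbon)
Conditions: n-BuLi (1.3 equiv), THF/HMPA, −78 °C; add 11; −78 → −30 °C
Reagents that add atoms: none beyond the two reactants
Why: Biellmann α-alkylation of the lithiated allylic sulfone with the allylic bromide forms the Ce–Cf bond with both E alkenes retained. The new sulfone stereocentre is transient and is destroyed in step 17.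

**Step 17**
Reactants: 22
Product: 23 (bis-TBS-protected target)
Conditions: Pd(dppp)Cl2 (5 mol%), LiBHEt3 (4 equiv), THF, 0 °C
Reagents that add atoms: none (hydride only)
Why: Torii–Tanaka Pd-catalysed hydrogenolysis delivers hydride to the less hindered π-allyl terminus, removing PhSO2 with retention of the trisubstituted alkene; no stereocentre is affected.

**Step 18**
Reactants: 23
Product: 24 (Sargachromanol C)
Conditions: TBAF (1 M in THF, 4 equiv), THF, 0 → 40 °C
Reagents that add atoms: none
Why: Fluoride removes both silyl groups, giving the free phenol and the (R)-allylic alcohol with both stereocentres unchanged.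

## Compound list
1 | 2-fluoro-5-nitrotoluene | Cc1cc([N+](=O)[O-])ccc1F | starting material
2 | 1-bromo-2-fluoro-3-methyl-5-nitrobenzene | Cc1cc([N+](=O)[O-])cc(Br)c1F | intermediate
3 | (3R)-linalool | C=C[C@](C)(O)CCC=C(C)C | starting material
4 | (3R)-1-(2-fluoro-3-methyl-5-nitrophenyl)-3,7-dimethyloct-6-en-3-ol | Cc1cc([N+](=O)[O-])cc(CC[C@](C)(O)CCC=C(C)C)c1F | intermediate
5 | (2R)-2,8-dimethyl-2-(4-methylpent-3-enyl)-6-nitrochromane | CC(C)=CCC[C@]1(C)CCc2cc([N+](=O)[O-])cc(C)c2O1 | intermediate
6 | (2R)-6-amino-2,8-dimethyl-2-(4-methylpent-3-enyl)chromane | CC(C)=CCC[C@]1(C)CCc2cc(N)cc(C)c2O1 | intermediate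
7 | (2R)-6-Bpin-2,8-dimethyl-2-(4-methylpent-3-enyl)chromane | CC(C)=CCC[C@]1(C)CCc2cc(B3OC(C)(C)C(C)(C)O3)cc(C)c2O1 | intermediate
8 | (2R)-2,8-dimethyl-2-(4-methylpent-3-enyl)chroman-6-ol | CC(C)=CCC[C@]1(C)CCc2cc(O)cc(C)c2O1 | intermediate
9 | 6-TBS ether of 8 | CC(C)=CCC[C@]1(C)CCc2cc(O[Si](C)(C)C(C)(C)C)cc(C)c2O1 | intermediate
10 | (2R)-2-[(3E)-5-hydroxy-4-methylpent-3-enyl]-6-(TBSO)-2,8-dimethylchromane | OC/C(C)=C/CC[C@]1(C)CCc2cc(O[Si](C)(C)C(C)(C)C)cc(C)c2O1 | intermediate
11 | (2R)-2-[(3E)-5-bromo-4-methylpent-3-enyl]-6-(TBSO)-2,8-dimethylchromane | BrC/C(C)=C/CC[C@]1(C)CCc2cc(O[Si](C)(C)C(C)(C)C)cc(C)c2O1 | intermediate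
12 | (2E)-4-acetoxy-2-methylbut-2-enal | O=C/C(C)=C/COC(C)=O | starting material
13 | (+)-B-allyldiisopinocampheylborane (from (−)-α-pinene; pinene stereochemistry not drawn) | C=CCB(C1CC2CC(C1C)C2(C)C)C1CC2CC(C1C)C2(C)C | starting material (reagent)
14 | (2E,4R)-3-methylhepta-2,6-diene-1,4-diol | C=CC[C@@H](O)/C(C)=C/CO | intermediate
15 | (2E,4R)-1,4-bis(TBSO)-3-methylhepta-2,6-diene | C=CC[C@@H](O[Si](C)(C)C(C)(C)C)/C(C)=C/CO[Si](C)(C)C(C)(C)C | intermediate
16 | 2-methyl-2-butene | CC=C(C)C | starting material (reagent)
17 | (2E,4R)-1,4-bis(TBSO)-3,7-dimethylocta-2,6-diene | CC(C)=CC[C@@H](O[Si](C)(C)C(C)(C)C)/C(C)=C/CO[Si](C)(C)C(C)(C)C | intermediate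
18 | (2E,4R)-4-(TBSO)-3,7-dimethylocta-2,6-dien-1-ol | CC(C)=CC[C@@H](O[Si](C)(C)C(C)(C)C)/C(C)=C/CO | intermediate
19 | (2E,4R)-1-bromo-4-(TBSO)-3,7-dimethylocta-2,6-diene | CC(C)=CC[C@@H](O[Si](C)(C)C(C)(C)C)/C(C)=C/CBr | intermediate
20 | sodium benzenesulfinate | [Na+].[O-]S(=O)c1ccccc1 | starting material (reagent)
21 | phenyl (2E,4R)-4-(TBSO)-3,7-dimethylocta-2,6-dienyl sulfone | CC(C)=CC[C@@H](O[Si](C)(C)C(C)(C)C)/C(C)=C/CS(=O)(=O)c1ccccc1 | intermediate
22 | coupled allylic sulfone (epimeric at the sulfone carbon, undefined there) | CC(C)=CC[C@@H](O[Si](C)(C)C(C)(C)C)/C(C)=C/C(S(=O)(=O)c1ccccc1)C/C(C)=C/CC[C@]1(C)CCc2cc(O[Si](C)(C)C(C)(C)C)cc(C)c2O1 | intermediate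
23 | bis-TBS-protected Sargachromanol C | CC(C)=CC[C@@H](O[Si](C)(C)C(C)(C)C)/C(C)=C/CC/C(C)=C/CC[C@]1(C)CCc2cc(O[Si](C)(C)C(C)(C)C)cc(C)c2O1 | intermediate
24 | Sargachromanol C | CC(C)=CC[C@@H](O)/C(C)=C/CC/C(C)=C/CC[C@]1(C)CCc2cc(O)cc(C)c2O1 | target

## Totals
Total steps: 18, counting the side-chain branch (steps 10–15). Longest linear sequence: 12 steps (steps 1–9, then 16, 17, 18).

## Three steps most likely to fail
1. **Step 3 (hindered tertiary-alkoxide SNAr).** The fluoride is flanked by a methyl group and the alkyl chain. Fallback: change the ring-closing mechanism to a Pd (tBuBrettPhos) or Cu (Ullmann-type) intramolecular C–O coupling of the tertiary alcohol. The Suzuki coupling would use a 1-iodo-2-bromo-3-methyl-5-silyloxy arene, coupling at C–I and closing on C–Br.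
2. **Step 8 (SeO2 E-methyl oxidation).** It may give poor E/Z selectivity or over-oxidation to the aldehyde. Fallback: replace C–H oxidation with olefination. Cleave the prenyl alkene of 9 (OsO4/NaIO4) to the aldehyde, then do an E-selective HWE with triethyl 2-phosphonopropionate and reduce with DIBAL. Convert the resulting allylic alcohol to bromide 11 as in step 9.
3. **Steps 16–17 (sulfone alkylation and desulfonylation).** The γ-silyloxy allyl sulfone anion may eliminate OTBS, and the Pd/hydride step may be regio-unselective. Fallback: switch from convergent sulfone coupling to a linear build with a late stereocentre. Alkylate bromide 11 with the lithium enolate of tert-butyl acetate. Then reduce with DIBAL, perform an E-selective HWE with triethyl 2-phosphonopropionate, and reduce to the enal (DIBAL, MnO2). Finish with Brown allylation, then CM with 16, then TBAF.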